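**Plan**

Rings: A = cyclohexene, B = lactone fused to A, C = 2-pyrroline, D = azepane, E = pendant lactone.
Cuts, in retrosynthetic order: (i) in one operation the ring C bond from its CH2 to the ring-fusion sp2 carbon and the ring D bond N–CH2, giving an N-alkenyl aziridine with a 4-chlorobutyl arm; (ii) the N–C(sp2) bond, giving an alkenyl triflate and an NH-aziridine; (iii) ring B at the bond from its α-carbon to the ring-fusion carbon, and ring A back to a quinone monoketal.
Enabling feature: ring C is a cyclic enamine whose N–CH(ring E)–CH2 edge is a 2-substituted aziridine in disguise and whose C=C–N unit is the enamine of the ring A ketone; the same N carries the (CH2)4 arm from the quaternary carbinol carbon, so N is the atom shared by rings C and D.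
Forward order: ring A (steps 2–5), ring B (steps 6–8), triflate (steps 9–11); ring E and the aziridine separately (steps 12–17); C–N coupling (18); one cascade expands the aziridine to ring C and closes ring D (19); desilylation (20).
Stereochemistry: a catalytic asymmetric conjugate addition sets the first ring A centre, and the others are relayed from it (trans alkylation, axial hydride delivery, oxidation anti to ethyl, tether-enforced cis lactone fusion, convex-face hydrogenation). The ring E and aziridine centres come from a D-serine-derived aldehyde (anti addition, cis hydrogenation), and the aziridine CH centre is carried unchanged into ring C.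

Key step: step 19

Assumption: the (S,R,R) antipode of the phosphoramidite ligand is taken to give the (5R) adduct 4; if the sense of induction proves opposite, the mirror-image ligand is used and nothing else changes.

**Step 1**
Reactants: 1 4-(benzyloxy)but-1-ene
Product: 2 [4-(benzyloxy)butyl]chlorobis(cyclopentadienyl)zirconium
Conditions: Cp2Zr(H)Cl (0.95 equiv), CH2Cl2, rt, until the suspension clears; solvent removed in vacuo under argon, residue taken up in Et2O
Reagents that add atoms: chlorobis(cyclopentadienyl)hydridozirconium, Cl[ZrH](C1C=CC=C1)C1C=CC=C1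
Why: Hydrozirconation adds Zr–H across the terminal alkene with the metal at the unhindered terminal carbon, so each molecule of alkene gives one primary alkylzirconocene chloride carrying a single transferable alkyl group, while the benzyl ether is inert and no stereocentre is formed.

**Step 2**
Reactants: 3 4,4-dimethoxycyclohexa-2,5-dien-1-one; 2 [4-(benzyloxy)butyl]chlorobis(cyclopentadienyl)zirconium
Product: 4 (5R)-5-[4-(benzyloxy)butyl]-4,4-dimethoxycyclohex-2-en-1-one
Conditions: 2 (1.5 equiv), (CuOTf)2·C6H6 (5 mol%), (S)-binaphthyl-2,2'-diyl N,N-bis[(R)-1-phenylethyl]phosphoramidite (10 mol%), Et2O, rt; aq. NH4Cl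
Reagents that add atoms: none
Why: Copper/phosphoramidite-catalysed enantioselective conjugate addition of alkylzirconocenes made by hydrozirconation is established for cyclic enones, and copper/phosphoramidite desymmetrisation of 4,4-dialkoxycyclohexadienones by alkylmetal reagents is likewise known, so the ligand should select between the enantiotopic alkene faces and set the stereocentre from which all ring A centres are relayed, while the adduct stays a zirconium enolate until the quench and cannot take up a second alkyl group.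

**Step 3**
Reactants: 4 (5R)-5-[4-(benzyloxy)butyl]-4,4-dimethoxycyclohex-2-en-1-one
Product: 5 (5R,6R)-5-[4-(benzyloxy)butyl]-6-ethyl-4,4-dimethoxycyclohex-2-en-1-one
Conditions: LiN(iPr)2, THF, −78 °C; EtI, DMPU, −78 to −20 °C
Reagents that add atoms: iodoethane, CCI
Why: Kinetic α'-deprotonation of the enone (there is no γ-hydrogen) and enolate alkylation anti to the neighbouring side chain should give the trans-5,6-disubstituted ketone, fixing the ethyl-bearing centre; the benzyl ether arm cannot alkylate the enolate, as a halide arm would.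

**Step 4**
Reactants: 5 (5R,6R)-5-[4-(benzyloxy)butyl]-6-ethyl-4,4-dimethoxycyclohex-2-en-1-one
Product: 7 (4R,5R,6R)-6-[4-(benzyloxy)butyl]-5-ethyl-4-hydroxycyclohex-2-en-1-one, via allylic alcohol ketal 6 (not isolated)
Conditions: NaBH4, CeCl3·7H2O, MeOH, −78 °C; then 1 M aq. oxalic acid, THF, 0 °C
Reagents that add atoms: water, O
Why: Luche 1,2-reduction delivers hydride axially so that the new hydroxyl is pseudo-equatorial and trans to the adjacent ethyl group, and mild hydrolysis of the allylic ketal then unveils the transposed 4-hydroxy-enone.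

**Step 5**
Reactants: 7 (4R,5R,6R)-6-[4-(benzyloxy)butyl]-5-ethyl-4-hydroxycyclohex-2-en-1-one
Product: 8 (4R,5S,6R)-6-[4-(benzyloxy)butyl]-5-ethyl-4,6-dihydroxycyclohex-2-en-1-one
Conditions: KN(SiMe3)2 (2.2 equiv), THF, −78 °C; 2-(phenylsulfonyl)-3-phenyloxaziridine, −78 °C; aq. NH4Cl
Reagents that add atoms: 2-(phenylsulfonyl)-3-phenyloxaziridine, O=S(=O)(c1ccccc1)N1OC1c1ccccc1
Why: With the alkoxide shielding the γ-position, the second equivalent of base forms only the α'-enolate, which is oxidised by the N-sulfonyloxaziridine anti to the adjacent ethyl group (enolate hydroxylation), giving the tertiary carbinol with OH trans and side chain cis to ethyl and removing the one proton whose loss could aromatise the ring.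

**Step 6**
Reactants: 8 (4R,5S,6R)-6-[4-(benzyloxy)butyl]-5-ethyl-4,6-dihydroxycyclohex-2-en-1-one
Product: 9 (1R,5R,6S)-5-[4-(benzyloxy)butyl]-6-ethyl-5-hydroxy-4-oxocyclohex-2-en-1-yl prop-2-enoate
Conditions: acryloyl chloride, Et3N, CH2Cl2, −78 °C
Reagents that add atoms: acryloyl chloride, C=CC(Cl)=O
Why: Acylation discriminates the secondary allylic alcohol from the hindered tertiary α-ketol, so only the former is esterified and no stereocentre is touched.

**Step 7**
Reactants: 9 (1R,5R,6S)-5-[4-(benzyloxy)butyl]-6-ethyl-5-hydroxy-4-oxocyclohex-2-en-1-yl prop-2-enoate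
Product: 10 (3aS,6R,7S,7aR)-6-[4-(benzyloxy)butyl]-7-ethyl-6-hydroxy-3-methylidenehexahydro-1-benzofuran-2,5-dione
Conditions: PBu3 (20 mol%), tBuOH–THF, rt
Reagents that add atoms: none
Why: Intramolecular Rauhut–Currier reaction (phosphine adds to the acrylate, the enolate adds to the enone β-carbon, phosphine is eliminated) in which the ester tether can reach only the face bearing the oxygen, so the α-methylene lactone must be cis-fused; the precedent is the same lactone-forming cyclisation of acrylates of 4-hydroxycyclohexadienones.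

**Step 8**
Reactants: 10 (3aS,6R,7S,7aR)-6-[4-(benzyloxy)butyl]-7-ethyl-6-hydroxy-3-methylidenehexahydro-1-benzofuran-2,5-dione
Product: 11 (3R,3aS,6R,7S,7aR)-7-ethyl-6-hydroxy-6-(4-hydroxybutyl)-3-methylhexahydro-1-benzofuran-2,5-dione
Conditions: H2 (1 atm), Pd/C, EtOAc–EtOH, rt
Reagents that add atoms: none
Why: Heterogeneous hydrogenation should add hydrogen to the exocyclic methylene from the convex face of the cis-fused bicycle (syn to the ring-fusion hydrogens), placing the methyl on the concave face as in the target, while the benzyl ether is hydrogenolysed in the same operation.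

**Step 9**
Reactants: 11 (3R,3aS,6R,7S,7aR)-7-ethyl-6-hydroxy-6-(4-hydroxybutyl)-3-methylhexahydro-1-benzofuran-2,5-dione
Product: 12 (3R,3aS,6R,7S,7aR)-6-(4-chlorobutyl)-7-ethyl-6-hydroxy-3-methylhexahydro-1-benzofuran-2,5-dione
Conditions: PPh3, N-chlorosuccinimide, CH2Cl2, 0 °C
Reagents that add atoms: N-chlorosuccinimide, O=C1CCC(=O)N1Cl
Why: Appel-type chlorination converts the unhindered primary alcohol by SN2 displacement of its oxyphosphonium ion, while the tertiary α-ketol does not react.

**Step 10**
Reactants: 12 (3R,3aS,6R,7S,7aR)-6-(4-chlorobutyl)-7-ethyl-6-hydroxy-3-methylhexahydro-1-benzofuran-2,5-dione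
Product: 13 (3R,3aS,6R,7S,7aR)-6-(4-chlorobutyl)-7-ethyl-3-methyl-6-[(triethylsilyl)oxy]hexahydro-1-benzofuran-2,5-dione
Conditions: Et3SiOTf, 2,6-lutidine, CH2Cl2, −78 to 0 °C
Reagents that add atoms: triethylsilyl trifluoromethanesulfonate, CC[Si](CC)(CC)OS(=O)(=O)C(F)(F)F
Why: A silyl triflate with 2,6-lutidine silylates even a tertiary alcohol, and the ether later blocks oxa-cyclisation onto the halide arm and α-ketol or α-iminol shifts.

**Step 11**
Reactants: 13 (3R,3aS,6R,7S,7aR)-6-(4-chlorobutyl)-7-ethyl-3-methyl-6-[(triethylsilyl)oxy]hexahydro-1-benzofuran-2,5-dione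
Product: 14 (3R,3aS,6R,7S,7aR)-6-(4-chlorobutyl)-7-ethyl-3-methyl-2-oxo-6-[(triethylsilyl)oxy]-2,3,3a,6,7,7a-hexahydro-1-benzofuran-5-yl trifluoromethanesulfonate
Conditions: KN(SiMe3)2 (1.05 equiv), THF, −78 °C; PhNTf2; aq. NH4Cl
Reagents that add atoms: N-phenylbis(trifluoromethanesulfonimide), O=S(=O)(N(c1ccccc1)S(=O)(=O)C(F)(F)F)C(F)(F)F
Why: The ketone can enolise only toward its CH2 side (the other α-carbon is quaternary) and is more acidic than the lactone, so enolate O-sulfonylation should give a single enol triflate.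

**Step 12**
Reactants: 15 tert-butyl (4R)-4-formyl-2,2-dimethyl-1,3-oxazolidine-3-carboxylate; 16 ethyl 2-(bromomethyl)prop-2-enoate
Product: 18 tert-butyl (4R)-2,2-dimethyl-4-[(2S)-4-methylidene-5-oxooxolan-2-yl]-1,3-oxazolidine-3-carboxylate, via bromozinc alkoxide 17 (not isolated)
Conditions: Zn dust, THF, 50 °C; aq. NH4Cl
Reagents that add atoms: none
Why: Zinc-mediated Barbier/Reformatsky-type allylation with in situ lactonisation is the standard α-methylene-γ-butyrolactone synthesis, and non-chelation-controlled addition to this N-Boc oxazolidine aldehyde should favour the anti amino-alcohol configuration required for ring E.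

**Step 13**
Reactants: 18 tert-butyl (4R)-2,2-dimethyl-4-[(2S)-4-methylidene-5-oxooxolan-2-yl]-1,3-oxazolidine-3-carboxylate
Product: 19 tert-butyl (4R)-2,2-dimethyl-4-[(2S,4S)-4-methyl-5-oxooxolan-2-yl]-1,3-oxazolidine-3-carboxylate
Conditions: H2 (1 atm), Pd/C, EtOAc, rt
Reagents that add atoms: none
Why: Hydrogenation of the exocyclic alkene from the lactone face opposite the bulky γ-substituent should give the cis α-methyl-γ-substituted lactone.

**Step 14**
Reactants: 19 tert-butyl (4R)-2,2-dimethyl-4-[(2S,4S)-4-methyl-5-oxooxolan-2-yl]-1,3-oxazolidine-3-carboxylate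
Product: 20 (3S,5S)-5-[(1R)-1-amino-2-hydroxyethyl]-3-methyloxolan-2-one hydrochloride
Conditions: HCl (4 M in dioxane), H2O (5 equiv), 0 °C to rt
Reagents that add atoms: hydrogen chloride, Cl
Why: Acidolysis removes both the N,O-acetonide and the Boc group, and the amine is kept as its hydrochloride so that it cannot attack the lactone.

**Step 15**
Reactants: 20 (3S,5S)-5-[(1R)-1-amino-2-hydroxyethyl]-3-methyloxolan-2-one hydrochloride
Product: 21 (3S,5S)-5-[(1R)-2-hydroxy-1-(tritylamino)ethyl]-3-methyloxolan-2-one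
Conditions: TrCl, Et3N, CH2Cl2, 0 °C
Reagents that add atoms: trityl chloride, ClC(c1ccccc1)(c1ccccc1)c1ccccc1
Why: Tritylation is selective for nitrogen over the primary hydroxyl, and the bulky group suppresses acyl transfer from the lactone to nitrogen (no stereocentre touched).

**Step 16**
Reactants: 21 (3S,5S)-5-[(1R)-2-hydroxy-1-(tritylamino)ethyl]-3-methyloxolan-2-one
Product: 23 (3S,5S)-3-methyl-5-[(2R)-1-tritylaziridin-2-yl]oxolan-2-one, via mesylate 22 (not isolated)
Conditions: MsCl, Et3N, THF, 0 °C then 65 °C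
Reagents that add atoms: none
Why: O-Mesylation and 3-exo-tet SN2 displacement by the tritylamine close the aziridine at the primary carbon, so the nitrogen-bearing stereocentre is not involved and keeps its configuration.

**Step 17**
Reactants: 23 (3S,5S)-3-methyl-5-[(2R)-1-tritylaziridin-2-yl]oxolan-2-one
Product: 24 (3S,5S)-5-[(2R)-aziridin-2-yl]-3-methyloxolan-2-one
Conditions: CF3CO2H, CHCl3–MeOH (1:1), 0 °C; aq. NaHCO3
Reagents that add atoms: none
Why: Mild acidolysis with methanol as cation scavenger removes the N-trityl group at 0 °C without ring opening because trifluoroacetate is non-nucleophilic, as is routine for N-trityl aziridines.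

**Step 18**
Reactants: 14 alkenyl triflate (name as in step 11); 24 (3S,5S)-5-[(2R)-aziridin-2-yl]-3-methyloxolan-2-one
Product: 25 (3R,3aS,6R,7S,7aR)-6-(4-chlorobutyl)-7-ethyl-3-methyl-5-{(2R)-2-[(2S,4S)-4-methyl-5-oxooxolan-2-yl]aziridin-1-yl}-6-[(triethylsilyl)oxy]-3a,6,7,7a-tetrahydro-1-benzofuran-2(3H)-one
Conditions: Pd2(dba)3 (5 mol%), rac-BINAP (12 mol%), Cs2CO3, toluene, 90 °C
Reagents that add atoms: none
Why: Palladium-catalysed C–N cross-coupling (Buchwald–Hartwig type) of an alkenyl triflate with an NH-aziridine, a small amine whose amido complex cannot undergo β-hydride elimination, should give the N-alkenyl aziridine with the double bond fixed toward the CH carbon, and the weak carbonate base spares lactones, chloride and stereocentres.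

**Step 19**
Reactants: 25 N-alkenyl aziridine (name as in step 18)
Product: 29 O-triethylsilyl ether of the target at its tertiary hydroxyl, via pyrroline chloride 26 (not isolated), via pyrroline iodide 27 (not isolated), via iminium iodide 28 (not isolated)
Conditions: NaI (5 equiv), pyridinium p-toluenesulfonate (10 mol%), MeCN (0.005 M), 80 °C; then K2CO3, 80 °C; aqueous work-up
Reagents that add atoms: none
Why: The N-alkenyl aziridine is an enamine, and its protonation by the pyridinium catalyst gives an aziridinium ion that iodide opens by SN2 at the unsubstituted CH2 (the other ring carbon is secondary and deactivated by the β C–O bond of ring E) to a 2-iodoethyl imine/enamine, whose enamine carbon then closes ring C as a 1-pyrroline, a net three-to-five ring expansion. The closest known reaction type is the iodide-promoted rearrangement of N-vinylaziridines to 1-pyrrolines (the aza counterpart of the acid/halide cyclopropyl-imine rearrangement), here run in tandem with Finkelstein exchange and intramolecular imine N-alkylation. Ring C closes by 5-exo-tet C-alkylation and ring D by 7-exo-tet N-alkylation of the pyrroline nitrogen, giving the bicyclic iminium iodide, which on treatment with K2CO3 loses its only α-proton (the other α-carbon is the quaternary silyloxy carbon) to give the tetrasubstituted enamine. No stereocentre is created in the product, since the transient ring-fusion CH becomes sp2, and the aziridine stereocentre passes unchanged into ring C because substitution occurs only at CH2. The step needs ring opening at CH2, C- over N-alkylation of the ring-opened species (N-alkylation only regenerates the aziridinium ion) and intramolecular over intermolecular N-alkylation; these are secured by the aziridine substitution pattern, the 5-exo geometry and high dilution, while the silyl ether blocks oxa-cyclisation and α-iminol rearrangement.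

**Step 20**
Reactants: 29 O-triethylsilyl ether of the target
Product: 30 CNP0186848.1 (target)
Conditions: HF·pyridine, THF, 0 °C to rt; aq. NaHCO3
Reagents that add atoms: none
Why: Fluoride cleaves the tertiary triethylsilyl ether, the enamine is only reversibly protonated to its iminium salt and returns on bicarbonate work-up, and the lactones are inert, so the target should result with all stereocentres intact (desilylation).

**Compound list**

1 | 4-(benzyloxy)but-1-ene | C=CCCOCc1ccccc1 | starting material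
2 | [4-(benzyloxy)butyl]chlorobis(cyclopentadienyl)zirconium | Cl[Zr](CCCCOCc1ccccc1)(C1C=CC=C1)C1C=CC=C1 | intermediate
3 | 4,4-dimethoxycyclohexa-2,5-dien-1-one | COC1(OC)C=CC(=O)C=C1 | starting material
4 | (5R)-5-[4-(benzyloxy)butyl]-4,4-dimethoxycyclohex-2-en-1-one | O=C1C=CC(OC)(OC)[C@H](CCCCOCc2ccccc2)C1 | intermediate
5 | (5R,6R)-5-[4-(benzyloxy)butyl]-6-ethyl-4,4-dimethoxycyclohex-2-en-1-one | CC[C@H]1C(=O)C=CC(OC)(OC)[C@@H]1CCCCOCc2ccccc2 | intermediate
6 | (1R,5R,6R)-5-[4-(benzyloxy)butyl]-6-ethyl-4,4-dimethoxycyclohex-2-en-1-ol | CC[C@H]1[C@H](O)C=CC(OC)(OC)[C@@H]1CCCCOCc2ccccc2 | intermediate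
7 | (4R,5R,6R)-6-[4-(benzyloxy)butyl]-5-ethyl-4-hydroxycyclohex-2-en-1-one | CC[C@H]1[C@H](O)C=CC(=O)[C@@H]1CCCCOCc2ccccc2 | intermediate
8 | (4R,5S,6R)-6-[4-(benzyloxy)butyl]-5-ethyl-4,6-dihydroxycyclohex-2-en-1-one | CC[C@H]1[C@H](O)C=CC(=O)[C@@]1(O)CCCCOCc2ccccc2 | intermediate
9 | (1R,5R,6S)-5-[4-(benzyloxy)butyl]-6-ethyl-5-hydroxy-4-oxocyclohex-2-en-1-yl prop-2-enoate | CC[C@H]1[C@H](OC(=O)C=C)C=CC(=O)[C@@]1(O)CCCCOCc2ccccc2 | intermediate
10 | (3aS,6R,7S,7aR)-6-[4-(benzyloxy)butyl]-7-ethyl-6-hydroxy-3-methylidenehexahydro-1-benzofuran-2,5-dione (cis-fused) | CC[C@H]1[C@@H]2OC(=O)C(=C)[C@@H]2CC(=O)[C@@]1(O)CCCCOCc3ccccc3 | intermediate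
11 | (3R,3aS,6R,7S,7aR)-7-ethyl-6-hydroxy-6-(4-hydroxybutyl)-3-methylhexahydro-1-benzofuran-2,5-dione | CC[C@H]1[C@@H]2OC(=O)[C@H](C)[C@@H]2CC(=O)[C@@]1(O)CCCCO | intermediate
12 | (3R,3aS,6R,7S,7aR)-6-(4-chlorobutyl)-7-ethyl-6-hydroxy-3-methylhexahydro-1-benzofuran-2,5-dione | CC[C@H]1[C@@H]2OC(=O)[C@H](C)[C@@H]2CC(=O)[C@@]1(O)CCCCCl | intermediate
13 | (3R,3aS,6R,7S,7aR)-6-(4-chlorobutyl)-7-ethyl-3-methyl-6-[(triethylsilyl)oxy]hexahydro-1-benzofuran-2,5-dione | CC[C@H]1[C@@H]2OC(=O)[C@H](C)[C@@H]2CC(=O)[C@@]1(O[Si](CC)(CC)CC)CCCCCl | intermediate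
14 | (3R,3aS,6R,7S,7aR)-6-(4-chlorobutyl)-7-ethyl-3-methyl-2-oxo-6-[(triethylsilyl)oxy]-2,3,3a,6,7,7a-hexahydro-1-benzofuran-5-yl trifluoromethanesulfonate | CC[C@H]1[C@@H]2OC(=O)[C@H](C)[C@@H]2C=C(OS(=O)(=O)C(F)(F)F)[C@@]1(O[Si](CC)(CC)CC)CCCCCl | intermediate
15 | tert-butyl (4R)-4-formyl-2,2-dimethyl-1,3-oxazolidine-3-carboxylate | O=C[C@H]1COC(C)(C)N1C(=O)OC(C)(C)C | starting material
16 | ethyl 2-(bromomethyl)prop-2-enoate | CCOC(=O)C(=C)CBr | starting material
17 | bromozinc alkoxide of ethyl (4S)-4-hydroxy-2-methylidene-4-[(4R)-3-Boc-2,2-dimethyl-1,3-oxazolidin-4-yl]butanoate | CC(C)(C)OC(=O)N1[C@@H]([C@@H](O[Zn]Br)CC(=C)C(=O)OCC)COC1(C)C | intermediate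
18 | tert-butyl (4R)-2,2-dimethyl-4-[(2S)-4-methylidene-5-oxooxolan-2-yl]-1,3-oxazolidine-3-carboxylate | CC(C)(C)OC(=O)N1[C@@H]([C@@H]2CC(=C)C(=O)O2)COC1(C)C | intermediate
19 | tert-butyl (4R)-2,2-dimethyl-4-[(2S,4S)-4-methyl-5-oxooxolan-2-yl]-1,3-oxazolidine-3-carboxylate | CC(C)(C)OC(=O)N1[C@@H]([C@@H]2C[C@H](C)C(=O)O2)COC1(C)C | intermediate
20 | (3S,5S)-5-[(1R)-1-amino-2-hydroxyethyl]-3-methyloxolan-2-one hydrochloride | [Cl-].[NH3+][C@@H]([C@@H]1C[C@H](C)C(=O)O1)CO | intermediate
21 | (3S,5S)-5-[(1R)-2-hydroxy-1-(tritylamino)ethyl]-3-methyloxolan-2-one | OC[C@@H](NC(c1ccccc1)(c1ccccc1)c1ccccc1)[C@@H]1C[C@H](C)C(=O)O1 | intermediate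
22 | O-methanesulfonate of 21 | CS(=O)(=O)OC[C@@H](NC(c1ccccc1)(c1ccccc1)c1ccccc1)[C@@H]1C[C@H](C)C(=O)O1 | intermediate
23 | (3S,5S)-3-methyl-5-[(2R)-1-tritylaziridin-2-yl]oxolan-2-one | C(c1ccccc1)(c1ccccc1)(c1ccccc1)N1C[C@@H]1[C@@H]1C[C@H](C)C(=O)O1 | intermediate
24 | (3S,5S)-5-[(2R)-aziridin-2-yl]-3-methyloxolan-2-one | N1C[C@@H]1[C@@H]1C[C@H](C)C(=O)O1 | intermediate
25 | N-alkenyl aziridine: 14 with OTf replaced by the (2R)-2-[(2S,4S)-4-methyl-5-oxooxolan-2-yl]aziridin-1-yl group | CC[C@H]1[C@@H]2OC(=O)[C@H](C)[C@@H]2C=C(N3C[C@@H]3[C@@H]4C[C@H](C)C(=O)O4)[C@@]1(O[Si](CC)(CC)CC)CCCCCl | intermediate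
26 | 1-pyrroline (rings A, B, C, E; 4-chlorobutyl arm; ring-fusion CH of either configuration) | CC[C@H]1[C@@H]2OC(=O)[C@H](C)[C@@H]2C2C(=N[C@@H]([C@@H]3C[C@H](C)C(=O)O3)C2)[C@@]1(O[Si](CC)(CC)CC)CCCCCl | intermediate
27 | 1-pyrroline with 4-iodobutyl arm | CC[C@H]1[C@@H]2OC(=O)[C@H](C)[C@@H]2C2C(=N[C@@H]([C@@H]3C[C@H](C)C(=O)O3)C2)[C@@]1(O[Si](CC)(CC)CC)CCCCI | intermediate
28 | pentacyclic iminium iodide (rings A–E, C=N+ at the ring A/C/D junction) | CC[C@H]1[C@@H]2OC(=O)[C@H](C)[C@@H]2C2C3=[N+](CCCC[C@]31O[Si](CC)(CC)CC)[C@@H]([C@@H]1C[C@H](C)C(=O)O1)C2.[I-] | intermediate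
29 | O-triethylsilyl ether of the target at the tertiary hydroxyl | CC[C@H]1[C@@H]2OC(=O)[C@H](C)[C@@H]2C2=C3N(CCCC[C@]31O[Si](CC)(CC)CC)[C@@H]([C@@H]1C[C@H](C)C(=O)O1)C2 | intermediate
30 | CNP0186848.1 | CC[C@H]1[C@@H]2OC(=O)[C@H](C)[C@@H]2C2=C3N(CCCC[C@]31O)[C@@H]([C@@H]1C[C@H](C)C(=O)O1)C2 | target

**Count**

Total: 20 steps. Longest linear sequence: 14 steps (steps 1–11, then 18–20); the aziridine branch is steps 12–17.

**Steps most likely to fail, with fallbacks**

Step 19. The aziridine may open sluggishly or at the substituted carbon, the N-alkenyl aziridine may undergo a thermal hydrogen shift instead, or the seven-membered N-alkylation may lose to oligomerisation. The fallback builds ring C by enolate alkylation and cyclodehydration instead of ring expansion. It sets out from 19 and 13 and returns at 26. Acetonide methanolysis of 19 (p-TsOH cat., MeOH) gives tert-butyl N-{(1R)-2-hydroxy-1-[(2S,4S)-4-methyl-5-oxooxolan-2-yl]ethyl}carbamate F1. SOCl2/imidazole followed by RuCl3 (cat.)/NaIO4 converts it into the cyclic sulfamidate tert-butyl (4R)-4-[(2S,4S)-4-methyl-5-oxooxolan-2-yl]-1,2,3-oxathiazolidine-3-carboxylate 2,2-dioxide F2. The potassium enolate of 13 (KN(SiMe3)2, THF, −78 °C), which can form only at the CH2 α-carbon, opens F2 at its CH2–O carbon, and aqueous citric acid hydrolyses the N-sulfate to the γ-(Boc-amino) ketone F3. Boc removal with Me3SiOTf/2,6-lutidine then MeOH frees the amine, which condenses with the ketone to give 26. From 26 the NaI/K2CO3 treatment of step 19 continues to 29.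

Step 18. Oxidative addition and reductive elimination at an alkenyl carbon flanked by the quaternary silyloxy centre may be slow, letting triflate hydrolysis or N-alkylation of the aziridine by the chloride arm take over. The fallback reverses the polarity of the coupling. It sets out from 14 and returns at 25. Miyaura borylation of 14 (B2pin2, PdCl2(dppf), KOPh, toluene, 60 °C) gives the alkenyl pinacol boronate F4. Chan–Lam N-alkenylation of 24 with F4 (Cu(OAc)2, pyridine, 4 Å sieves, air, CH2Cl2, rt) then gives 25.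

Step 7. The phosphine may add reversibly without cyclisation onto the mono-enone, which is less electrophilic than the dienones of the precedent, or may oligomerise the acrylate. The fallback uses a stabilised carbanion and a later olefination. It sets out from 8 and returns at 10. Esterification of 8 with diethylphosphonoacetic acid (DCC, DMAP, CH2Cl2) gives the 4-O-(diethylphosphonoacetyl) ester F5. Intramolecular Michael addition (Cs2CO3, MeCN, rt) gives the cis-fused α-(diethoxyphosphoryl) lactone F6. Horner–Wadsworth–Emmons methylenation with aqueous formaldehyde/K2CO3 gives 10.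

**Further compounds**

F1 | step 19 | tert-butyl N-{(1R)-2-hydroxy-1-[(2S,4S)-4-methyl-5-oxooxolan-2-yl]ethyl}carbamate | OC[C@@H](NC(=O)OC(C)(C)C)[C@@H]1C[C@H](C)C(=O)O1
F2 | step 19 | tert-butyl (4R)-4-[(2S,4S)-4-methyl-5-oxooxolan-2-yl]-1,2,3-oxathiazolidine-3-carboxylate 2,2-dioxide | O=S1(=O)OC[C@H]([C@@H]2C[C@H](C)C(=O)O2)N1C(=O)OC(C)(C)C
F3 | step 19 | 13 alkylated at its CH2 α-carbon by the (2R)-2-(Boc-amino)-2-[(2S,4S)-4-methyl-5-oxooxolan-2-yl]ethyl group | CC[C@H]1[C@@H]2OC(=O)[C@H](C)[C@@H]2C(C[C@@H](NC(=O)OC(C)(C)C)[C@@H]3C[C@H](C)C(=O)O3)C(=O)[C@@]1(O[Si](CC)(CC)CC)CCCCCl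
F4 | step 18 | alkenyl pinacol boronate corresponding to triflate 14 | CC[C@H]1[C@@H]2OC(=O)[C@H](C)[C@@H]2C=C(B3OC(C)(C)C(C)(C)O3)[C@@]1(O[Si](CC)(CC)CC)CCCCCl
F5 | step 7 | 4-O-(diethylphosphonoacetyl) ester of diol 8 | CC[C@H]1[C@H](OC(=O)CP(=O)(OCC)OCC)C=CC(=O)[C@@]1(O)CCCCOCc2ccccc2
F6 | step 7 | cis-fused α-(diethoxyphosphoryl) lactone, phosphonate analogue of 10 | CC[C@H]1[C@@H]2OC(=O)C(P(=O)(OCC)OCC)[C@@H]2CC(=O)[C@@]1(O)CCCCOCc3ccccc3
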